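The C3–C4 bond of pyranone ring C is the strategic cut: the C4 ketone is read as an aldehyde C–H on ring A added across a C2=C3 double bond. One rhodium-catalysed enantioselective intramolecular hydroacylation closes ring C and creates the only stereocentre, C2, by hydride delivery. The step exploits the unsubstituted C3 methylene lying between the C4 carbonyl and a C2 that carries both O1 and ring B. Its precursor is therefore achiral: a 1-arylvinyl aryl ether (ring B on the vinyl carbon, O1 on ring A) with a formyl group ortho to the ether oxygen, assembled from two protected, prenylated fragments by esterification and carbonyl methylenation.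

Key step: step 10

Assumption: which antipode of the bisphosphine delivers the (2S) product in step 10 cannot be derived from first principles; it is assigned by a model run. Abbreviations: TBS = tert-butyldimethylsilyl, prenyl = 3-methylbut-2-en-1-yl.

Step 1
Reactants: 1 2,4,6-trihydroxybenzaldehyde; 2 prenyl bromide (1-bromo-3-methylbut-2-ene)
Product: 3 2,4,6-trihydroxy-3-prenylbenzaldehyde
Conditions: DBU, THF, 0 °C to rt
Reagents that add atoms: none
Why: C-prenylation of an acylphloroglucinol phenoxide under amidine base should take place at one of the two free ring carbons, which are equivalent by symmetry, so that a single mono-C-prenyl isomer is expected beside separable O-alkyl and bis-alkyl by-products.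

Step 2
Reactants: 3 2,4,6-trihydroxy-3-prenylbenzaldehyde
Product: 4 4,6-bis(TBS-oxy)-2-hydroxy-3-prenylbenzaldehyde
Conditions: TBSCl (2.1 equiv), imidazole, DMF, 0 °C
Reagents that add atoms: tert-butyldimethylsilyl chloride CC(C)(C)[Si](C)(C)Cl
Why: Regioselective phenol silylation, in which the 4-OH (para to the formyl group, most acidic, not hydrogen-bonded) and then the 6-OH (only one ortho neighbour) should react before the 2-OH, which is hydrogen-bonded to the formyl group and flanked by the prenyl chain.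

Step 3
Reactants: 5 3-bromo-4,5-dihydroxybenzaldehyde
Product: 6 3-bromo-4,5-bis(TBS-oxy)benzaldehyde
Conditions: TBSCl (2.5 equiv), imidazole, DMF, rt
Reagents that add atoms: tert-butyldimethylsilyl chloride CC(C)(C)[Si](C)(C)Cl
Why: Standard silylation of both catechol hydroxyls, which should make ring B inert to the palladium, titanium and rhodium reagents used later.

Step 4
Reactants: 6 3-bromo-4,5-bis(TBS-oxy)benzaldehyde; 7 tributyl(prenyl)stannane
Product: 8 3,4-bis(TBS-oxy)-5-prenylbenzaldehyde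
Conditions: Pd(PPh3)4 (5 mol%), DMF, 100 °C
Reagents that add atoms: none
Why: Stille cross-coupling of the aryl bromide with the allylic stannane, in which bond formation at the unsubstituted allyl terminus should give the linear prenyl arene while aldehyde and silyl ethers are inert under the neutral conditions.

Step 5
Reactants: 8 3,4-bis(TBS-oxy)-5-prenylbenzaldehyde
Product: 9 3,4-bis(TBS-oxy)-5-prenylbenzoic acid
Conditions: NaClO2, NaH2PO4, 2-methyl-2-butene (excess), t-BuOH–H2O, rt
Reagents that add atoms: sodium chlorite [Na+].[O-]Cl=O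
Why: Pinnick oxidation under buffered conditions, with excess 2-methyl-2-butene scavenging hypochlorous acid so that the prenyl double bond and the aryl silyl ethers should survive.

Step 6
Reactants: 9 3,4-bis(TBS-oxy)-5-prenylbenzoic acid; 4 4,6-bis(TBS-oxy)-2-hydroxy-3-prenylbenzaldehyde
Product: 11 2-formyl-3,5-bis(TBS-oxy)-6-prenylphenyl 3,4-bis(TBS-oxy)-5-prenylbenzoate, via aroyl chloride 10 (not isolated)
Conditions: 1-chloro-N,N,2-trimethylprop-1-en-1-amine, CH2Cl2, 0 °C to rt; then 4, Et3N, DMAP (cat.), CH2Cl2, 0 °C to rt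
Reagents that add atoms: none
Why: Acid chloride formation under neutral conditions with the Ghosez reagent followed by DMAP-catalysed O-acylation of the only free phenol of 4 should give the aryl ester without loss of silyl groups.

Step 7
Reactants: 11 2-formyl-3,5-bis(TBS-oxy)-6-prenylphenyl 3,4-bis(TBS-oxy)-5-prenylbenzoate
Product: 12 2-(dimethoxymethyl)-3,5-bis(TBS-oxy)-6-prenylphenyl 3,4-bis(TBS-oxy)-5-prenylbenzoate
Conditions: HC(OMe)3, MeOH (2 equiv), pyridinium p-toluenesulfonate (cat.), CH2Cl2, rt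
Reagents that add atoms: trimethyl orthoformate COC(OC)OC; methanol CO
Why: Acid-catalysed acetalisation of the electron-rich aldehyde, driven by the orthoformate as water scavenger, masks the formyl group against the titanium methylidene of the next step.

Step 8
Reactants: 12 2-(dimethoxymethyl)-3,5-bis(TBS-oxy)-6-prenylphenyl 3,4-bis(TBS-oxy)-5-prenylbenzoate
Product: 13 2-{1-[3,4-bis(TBS-oxy)-5-prenylphenyl]ethenyloxy}-4,6-bis(TBS-oxy)-3-prenylbenzaldehyde dimethyl acetal
Conditions: Cp2TiMe2 (3 equiv), toluene, 70 °C, dark; chromatography on Et3N-deactivated silica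
Reagents that add atoms: dimethyltitanocene C[Ti+2]C.[cH-]1cccc1.[cH-]1cccc1
Why: Petasis methylenation, in which Cp2Ti=CH2 formed on heating adds [2+2] to the ester carbonyl and cycloreverts to the 1-arylvinyl aryl ether (a conversion well established for aryl benzoates), while acetal, silyl ethers and trisubstituted alkenes are inert.

Step 9
Reactants: 13 2-{1-[3,4-bis(TBS-oxy)-5-prenylphenyl]ethenyloxy}-4,6-bis(TBS-oxy)-3-prenylbenzaldehyde dimethyl acetal
Product: 14 2-{1-[3,4-bis(TBS-oxy)-5-prenylphenyl]ethenyloxy}-4,6-bis(TBS-oxy)-3-prenylbenzaldehyde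
Conditions: pyridinium p-toluenesulfonate (cat.), acetone–H2O 9:1, 0 °C; NaHCO3 quench
Reagents that add atoms: water O
Why: Acid-catalysed hydrolysis of the dimethyl acetal of a 2,4,6-trioxygenated benzaldehyde should be faster by orders of magnitude than protonation of the aryl enol ether, so the aldehyde is released at 0 °C with the enol ether intact.

Step 10
Reactants: 14 2-{1-[3,4-bis(TBS-oxy)-5-prenylphenyl]ethenyloxy}-4,6-bis(TBS-oxy)-3-prenylbenzaldehyde
Product: 15 (2S)-5,7-bis(TBS-oxy)-2-[3,4-bis(TBS-oxy)-5-prenylphenyl]-8-prenylchroman-4-one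
Conditions: [Rh(cod)Cl]2 (2.5 mol%), DTBM-SEGPHOS (5.5 mol%; ligand enantiomer chosen for the (2S) product), Na[B(3,5-(CF3)2C6H3)4] (5 mol%), THF, 60 °C
Reagents that add atoms: none
Why: Proposed new method: the cationic monovalent rhodium–bisphosphine complex should insert into the aldehyde C–H bond of 14 to give an acyl rhodium hydride (trivalent rhodium), the ortho-held C2=C3 enol ether coordinates, reversible hydride migration places hydrogen on C2 and rhodium on the terminal C3, and C–C reductive elimination from the seven-membered acyl(alkyl)rhodacycle forms the C3–C4 bond. The closest known reaction type is the enantioselective rhodium-catalysed endo-selective intramolecular hydroacylation of 1,1-disubstituted alkenes held ortho to an aromatic aldehyde (2-(2-arylallyl)benzaldehydes to 3-aryl-1-tetralones, N-vinyl- and N-allylindole-2-carbaldehydes), of which 14 is the oxygen analogue with the alkene as an enol ether, a substrate class not yet shown. Ring C is closed in the 6-endo-trig mode, a formal anti-Markovnikov hydroacylation. The C2 stereocentre arises from hydride delivery to one face of the prochiral 1,1-disubstituted alkene under control of the chiral bisphosphine alone, since 14 is achiral. The step needs endo over exo closure, secured by the fully substituted C2 (reductive elimination to a quaternary carbon from the six-membered rhodacycle is slow and hydrometalation is reversible, whereas a carbene catalyst would give the exo benzofuranone), and it needs chemoselectivity for the enol ether over the two prenyl groups, secured because these are trisubstituted and cannot reach the acyl rhodium centre in a small ring. The alkene has no allylic hydrogen, so isomerisation by the rhodium hydride cannot compete, and the two ortho oxygen substituents of the electron-rich aldehyde should disfavour decarbonylation.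

Step 11
Reactants: 15 (2S)-5,7-bis(TBS-oxy)-2-[3,4-bis(TBS-oxy)-5-prenylphenyl]-8-prenylchroman-4-one
Product: 16 (2S)-5,7-dihydroxy-2-[3,4-dihydroxy-5-prenylphenyl]-8-prenylchroman-4-one (target)
Conditions: HF·pyridine, pyridine, THF, 0 °C to rt
Reagents that add atoms: none
Why: Fluoride cleavage of the four aryl silyl ethers under buffered, weakly acidic conditions should form neither phenoxide nor enolate, so ring C stays closed and C2 keeps its configuration, and should not cyclise the prenyl chains onto the neighbouring hydroxyls.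

Compound list
1 | 2,4,6-trihydroxybenzaldehyde | O=Cc1c(O)cc(O)cc1O | starting material
2 | prenyl bromide (1-bromo-3-methylbut-2-ene) | CC(C)=CCBr | starting material
3 | 2,4,6-trihydroxy-3-prenylbenzaldehyde | O=Cc1c(O)c(CC=C(C)C)c(O)cc1O | intermediate
4 | 4,6-bis(TBS-oxy)-2-hydroxy-3-prenylbenzaldehyde | O=Cc1c(O)c(CC=C(C)C)c(O[Si](C)(C)C(C)(C)C)cc1O[Si](C)(C)C(C)(C)C | intermediate
5 | 3-bromo-4,5-dihydroxybenzaldehyde | O=Cc1cc(O)c(O)c(Br)c1 | starting material
6 | 3-bromo-4,5-bis(TBS-oxy)benzaldehyde | O=Cc1cc(O[Si](C)(C)C(C)(C)C)c(O[Si](C)(C)C(C)(C)C)c(Br)c1 | intermediate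
7 | tributyl(prenyl)stannane | CC(C)=CC[Sn](CCCC)(CCCC)CCCC | starting material
8 | 3,4-bis(TBS-oxy)-5-prenylbenzaldehyde | O=Cc1cc(O[Si](C)(C)C(C)(C)C)c(O[Si](C)(C)C(C)(C)C)c(CC=C(C)C)c1 | intermediate
9 | 3,4-bis(TBS-oxy)-5-prenylbenzoic acid | OC(=O)c1cc(O[Si](C)(C)C(C)(C)C)c(O[Si](C)(C)C(C)(C)C)c(CC=C(C)C)c1 | intermediate
10 | 3,4-bis(TBS-oxy)-5-prenylbenzoyl chloride (not isolated) | ClC(=O)c1cc(O[Si](C)(C)C(C)(C)C)c(O[Si](C)(C)C(C)(C)C)c(CC=C(C)C)c1 | intermediate
11 | 2-formyl-3,5-bis(TBS-oxy)-6-prenylphenyl 3,4-bis(TBS-oxy)-5-prenylbenzoate | O=Cc1c(OC(=O)c2cc(O[Si](C)(C)C(C)(C)C)c(O[Si](C)(C)C(C)(C)C)c(CC=C(C)C)c2)c(CC=C(C)C)c(O[Si](C)(C)C(C)(C)C)cc1O[Si](C)(C)C(C)(C)C | intermediate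
12 | 2-(dimethoxymethyl)-3,5-bis(TBS-oxy)-6-prenylphenyl 3,4-bis(TBS-oxy)-5-prenylbenzoate | COC(OC)c1c(OC(=O)c2cc(O[Si](C)(C)C(C)(C)C)c(O[Si](C)(C)C(C)(C)C)c(CC=C(C)C)c2)c(CC=C(C)C)c(O[Si](C)(C)C(C)(C)C)cc1O[Si](C)(C)C(C)(C)C | intermediate
13 | 2-{1-[3,4-bis(TBS-oxy)-5-prenylphenyl]ethenyloxy}-4,6-bis(TBS-oxy)-3-prenylbenzaldehyde dimethyl acetal | COC(OC)c1c(OC(=C)c2cc(O[Si](C)(C)C(C)(C)C)c(O[Si](C)(C)C(C)(C)C)c(CC=C(C)C)c2)c(CC=C(C)C)c(O[Si](C)(C)C(C)(C)C)cc1O[Si](C)(C)C(C)(C)C | intermediate
14 | 2-{1-[3,4-bis(TBS-oxy)-5-prenylphenyl]ethenyloxy}-4,6-bis(TBS-oxy)-3-prenylbenzaldehyde | O=Cc1c(OC(=C)c2cc(O[Si](C)(C)C(C)(C)C)c(O[Si](C)(C)C(C)(C)C)c(CC=C(C)C)c2)c(CC=C(C)C)c(O[Si](C)(C)C(C)(C)C)cc1O[Si](C)(C)C(C)(C)C | intermediate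
15 | (2S)-5,7-bis(TBS-oxy)-2-[3,4-bis(TBS-oxy)-5-prenylphenyl]-8-prenylchroman-4-one | CC(C)=CCc1cc([C@@H]2CC(=O)c3c(O[Si](C)(C)C(C)(C)C)cc(O[Si](C)(C)C(C)(C)C)c(CC=C(C)C)c3O2)cc(O[Si](C)(C)C(C)(C)C)c1O[Si](C)(C)C(C)(C)C | intermediate
16 | (2S)-5,7-dihydroxy-2-[3,4-dihydroxy-5-prenylphenyl]-8-prenylchroman-4-one | CC(C)=CCc1cc([C@@H]2CC(=O)c3c(O)cc(O)c(CC=C(C)C)c3O2)cc(O)c1O | target

Total step count: 11. Longest linear sequence: 9 steps (steps 3 to 11, from 5).

Steps most likely to fail

Step 10 (proposed method). Possible failure: decarbonylation of the acyl rhodium hydride, closure in the exo sense or by Lewis-acid-type attack of the enol ether on the aldehyde, or poor facial discrimination in the hydride transfer. The fallback uses known chemistry, closes the same bond, and sets the stereocentre before the ring closure. It sets out from acid 9 (through its chloride 10) and phenol 4 and comes back at 15.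
- Chloride 10 with MeNHOMe·HCl and Et3N should give the N-methoxy-N-methyl-3,4-bis(TBS-oxy)-5-prenylbenzamide F1.
- Chloromethyllithium (ICH2Cl, MeLi·LiBr, THF, −78 °C) should convert it into the 2-chloro-1-[3,4-bis(TBS-oxy)-5-prenylphenyl]ethanone F2.
- Noyori transfer hydrogenation (RuCl[(R,R)-TsDPEN](p-cymene), HCO2H–Et3N; the catalyst antipode is whichever gives the (S)-alcohol) should give the (S)-2-chloro-1-[3,4-bis(TBS-oxy)-5-prenylphenyl]ethanol F3.
- Mitsunobu etherification with 4 (PPh3, DIAD, toluene, 0 °C) should proceed with inversion to the (R)-2-[2-chloro-1-arylethoxy]-4,6-bis(TBS-oxy)-3-prenylbenzaldehyde F4.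
- Finkelstein exchange (NaI, butanone, 60 °C) should give the corresponding (R)-iodide F5.
- Carbene-catalysed intramolecular acylation of the primary iodide (3-ethyl-5-(2-hydroxyethyl)-4-methylthiazolium bromide, DBU, THF, 50 °C) should close ring C to 15 without touching C2. Here the Breslow intermediate acts as acyl anion in an SN2 closure, a reaction known for 2-(2-haloethoxy)benzaldehydes.

Step 9. Possible failure: attack of the enol ether carbon on the transient oxocarbenium ion (Prins-type closure towards a flavylium ion), or acid hydrolysis of the enol ether. The fallback forms the enol ether by C–O cross-coupling with the free aldehyde present, so no mask and no acid are needed. It sets out from aldehyde 8 and phenol 4 and comes back at 14.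
- MeMgBr (THF, −78 °C) should give the 1-[3,4-bis(TBS-oxy)-5-prenylphenyl]ethanol F6.
- Dess–Martin periodinane should give the 1-[3,4-bis(TBS-oxy)-5-prenylphenyl]ethanone F7.
- KN(SiMe3)2 and PhNTf2 (THF, −78 °C) should give the 1-[3,4-bis(TBS-oxy)-5-prenylphenyl]ethenyl trifluoromethanesulfonate F8.
- Palladium-catalysed coupling of this vinyl triflate with 4 (Pd2(dba)3, 2-(di-tert-butylphosphino)biphenyl, K3PO4, toluene, 80 °C) should give 14 directly.

Step 2. Possible failure: insufficient discrimination between the two hydroxyls ortho to the formyl group, giving a mixture of bis-silyl regioisomers. The fallback reverses the order, so that silylation takes place on the symmetric ring and the prenyl group is then delivered by a sigmatropic shift to the carbon next to the free hydroxyl. It sets out from 1 and comes back at 4.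
- TBSCl (2 equiv) and imidazole should give the 2-hydroxy-4,6-bis(TBS-oxy)benzaldehyde F9; its regiochemistry is unambiguous because the two ortho hydroxyls of 1 are equivalent.
- O-Alkylation with 3-chloro-3-methylbut-1-yne (DBU, CuCl2 cat., MeCN, 0 °C) should give the 2-(2-methylbut-3-yn-2-yloxy)-4,6-bis(TBS-oxy)benzaldehyde F10.
- Semi-hydrogenation (Pd on CaCO3 poisoned with Pb(OAc)2, quinoline, H2) should give the 2-(2-methylbut-3-en-2-yloxy)-4,6-bis(TBS-oxy)benzaldehyde F11.
- Aromatic Claisen rearrangement (toluene, 110 °C) should move the chain with allylic transposition to the only free ortho carbon and give 4.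

Further compounds
F1 | step 10 | N-methoxy-N-methyl-3,4-bis(TBS-oxy)-5-prenylbenzamide | CON(C)C(=O)c1cc(O[Si](C)(C)C(C)(C)C)c(O[Si](C)(C)C(C)(C)C)c(CC=C(C)C)c1
F2 | step 10 | 2-chloro-1-[3,4-bis(TBS-oxy)-5-prenylphenyl]ethanone | ClCC(=O)c1cc(O[Si](C)(C)C(C)(C)C)c(O[Si](C)(C)C(C)(C)C)c(CC=C(C)C)c1
F3 | step 10 | (S)-2-chloro-1-[3,4-bis(TBS-oxy)-5-prenylphenyl]ethanol | O[C@H](CCl)c1cc(O[Si](C)(C)C(C)(C)C)c(O[Si](C)(C)C(C)(C)C)c(CC=C(C)C)c1
F4 | step 10 | (R)-2-{2-chloro-1-[3,4-bis(TBS-oxy)-5-prenylphenyl]ethoxy}-4,6-bis(TBS-oxy)-3-prenylbenzaldehyde | O=Cc1c(O[C@@H](CCl)c2cc(O[Si](C)(C)C(C)(C)C)c(O[Si](C)(C)C(C)(C)C)c(CC=C(C)C)c2)c(CC=C(C)C)c(O[Si](C)(C)C(C)(C)C)cc1O[Si](C)(C)C(C)(C)C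
F5 | step 10 | (R)-2-{2-iodo-1-[3,4-bis(TBS-oxy)-5-prenylphenyl]ethoxy}-4,6-bis(TBS-oxy)-3-prenylbenzaldehyde | O=Cc1c(O[C@@H](CI)c2cc(O[Si](C)(C)C(C)(C)C)c(O[Si](C)(C)C(C)(C)C)c(CC=C(C)C)c2)c(CC=C(C)C)c(O[Si](C)(C)C(C)(C)C)cc1O[Si](C)(C)C(C)(C)C
F6 | step 9 | 1-[3,4-bis(TBS-oxy)-5-prenylphenyl]ethanol (racemic) | CC(O)c1cc(O[Si](C)(C)C(C)(C)C)c(O[Si](C)(C)C(C)(C)C)c(CC=C(C)C)c1
F7 | step 9 | 1-[3,4-bis(TBS-oxy)-5-prenylphenyl]ethanone | CC(=O)c1cc(O[Si](C)(C)C(C)(C)C)c(O[Si](C)(C)C(C)(C)C)c(CC=C(C)C)c1
F8 | step 9 | 1-[3,4-bis(TBS-oxy)-5-prenylphenyl]ethenyl trifluoromethanesulfonate | C=C(OS(=O)(=O)C(F)(F)F)c1cc(O[Si](C)(C)C(C)(C)C)c(O[Si](C)(C)C(C)(C)C)c(CC=C(C)C)c1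
F9 | step 2 | 2-hydroxy-4,6-bis(TBS-oxy)benzaldehyde | O=Cc1c(O)cc(O[Si](C)(C)C(C)(C)C)cc1O[Si](C)(C)C(C)(C)C
F10 | step 2 | 2-(2-methylbut-3-yn-2-yloxy)-4,6-bis(TBS-oxy)benzaldehyde | O=Cc1c(OC(C)(C)C#C)cc(O[Si](C)(C)C(C)(C)C)cc1O[Si](C)(C)C(C)(C)C
F11 | step 2 | 2-(2-methylbut-3-en-2-yloxy)-4,6-bis(TBS-oxy)benzaldehyde | O=Cc1c(OC(C)(C)C=C)cc(O[Si](C)(C)C(C)(C)C)cc1O[Si](C)(C)C(C)(C)C
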